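Ring A is cut at the two bonds that flank its bare C1–C2 ethano unit (eudesmane numbering): C1–C10, at the methyl-bearing quaternary ring-fusion carbon, and C2–C3, beside the methylidene carbon C4. One Lewis-acid-promoted inverse-electron-demand Diels–Alder reaction makes both: phenyl vinyl sulfide, a traceless ethylene equivalent, adds across C3 and C10 of a cross-conjugated dienone built on ring B from (−)-menthone, whose C3=C4–C5=C10 diene carries the C6 carbonyl on C5 and a CH2SiMe3 group on C4. This closes ring A and sets C10; the silyl group then unveils the C4(15) methylidene and H-5, and one dissolving-metal reduction removes sulfur and sets the equatorial C6 alcohol.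

Key step: step 4

Remark: eudesmane numbering is used for all intermediates (ring A = C1–C5 and C10; ring B = C5–C10; C14 = methyl on C10; C15 = exocyclic carbon on C4; oxygen on C6; isopropyl on C7; α/β refer to the drawing with the C10 methyl β); the sulfur-bearing carbon C2 of 10 and 11 is left undefined because step 6 erases it; (−)-menthone free of isomenthone is assumed as the commercial source of chirality.

Step 1
Reactants: 1 (−)-menthone, (2S,5R)-5-methyl-2-(propan-2-yl)cyclohexan-1-one
Product: 3 (S)-piperitone, (6S)-3-methyl-6-(propan-2-yl)cyclohex-2-en-1-one, via kinetic trimethylsilyl enol ether 2 (not isolated)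
Conditions: LiN(iPr)2, THF, −78 °C; Me3SiCl; then Pd(OAc)2 (10 mol %), O2 (1 atm), DMSO, rt
Reagents that add atoms: none
Why: Kinetic deprotonation at the unhindered methylene leaves the isopropyl-bearing stereocentre (future C7) untouched, and Saegusa–Ito dehydrogenation of the silyl enol ether (β-hydride loss from the methyl-bearing carbon) should give the enone.

Step 2
Reactants: 3 (S)-piperitone
Product: 4 (6S)-2-iodo-3-methyl-6-(propan-2-yl)cyclohex-2-en-1-one
Conditions: I2, pyridine, CH2Cl2, 0 °C → rt, dark
Reagents that add atoms: iodine, II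
Why: Pyridine-mediated α-iodination of the enone (conjugate addition of pyridine, iodination of the enolate, elimination) should place iodine on the future C5 under conditions too mild to enolise the C7 stereocentre.

Step 3
Reactants: 4 (6S)-2-iodo-3-methyl-6-(propan-2-yl)cyclohex-2-en-1-one; 5 2-bromo-3-(trimethylsilyl)prop-1-ene
Product: 8 (6S)-3-methyl-6-(propan-2-yl)-2-[3-(trimethylsilyl)prop-1-en-2-yl]cyclohex-2-en-1-one, via alkenylmagnesium bromide 6 (not isolated), via alkenylzinc bromide 7 (not isolated)
Conditions: 5, Mg, THF, 40 °C; ZnBr2, 0 °C; then 4, Pd(PPh3)4 (5 mol %), THF, 45 °C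
Reagents that add atoms: none
Why: Negishi cross-coupling of the α-iodoenone with the alkenylzinc halide should join C4 to C5 without touching the ketone or the allylsilane, under non-basic conditions that do not epimerise C7.

Step 4
Reactants: 8 (6S)-3-methyl-6-(propan-2-yl)-2-[3-(trimethylsilyl)prop-1-en-2-yl]cyclohex-2-en-1-one; 9 phenyl vinyl sulfide, (ethenylsulfanyl)benzene
Product: 10 (2S,4aS)-4a-methyl-6-(phenylsulfanyl)-2-(propan-2-yl)-8-[(trimethylsilyl)methyl]-3,4,4a,5,6,7-hexahydronaphthalen-1(2H)-one, epimers at the sulfur-bearing carbon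
Conditions: Me2AlCl (1.2 equiv), 9 (4 equiv), CH2Cl2, −78 → −20 °C
Reagents that add atoms: none
Why: Me2AlCl on the C6 carbonyl turns the C3=C4–C5=C10 unit into an electron-poor 2-acyl diene whose terminus C10 is the enone β-carbon, and the electron-rich vinyl sulfide should add across C10 and C3 in an inverse-electron-demand Diels–Alder reaction, a type known for 2-carbonyl-substituted 1,3-dienes with vinyl sulfides and enol ethers. The addition is expected to be strongly asynchronous or stepwise: the CH2 terminus of the sulfide attacks C10 (Mukaiyama–Michael type, forming C1–C10 and a thionium ion at C2), and the γ-carbon C3 of the aluminium dienolate then closes on C2, so ring A forms in a [4+2] mode whose second event is a 6-exo-trig closure that restores the C4=C5 enone with the CH2SiMe3 group intact. Regiochemistry follows from the polarity of both partners (nucleophilic CH2 to the enone β-carbon C10, thionium carbon to the dienolate terminus C3). The quaternary centre C10 is controlled by C7: with aluminium held on the C7 side of the carbonyl by the bulky C5 substituent, A(1,3) strain should turn the isopropyl group pseudoaxial on the β face, and antiperiplanar attack at C10 should then come from the α face, giving C1 α and the C10 methyl β; the C10 epimer is a diastereomer (C7 is not enolised here) and would be removed by chromatography at this stage. The sulfur-bearing C2 forms without control and is erased in step 6. The step needs periselectivity for the all-carbon diene over the C10=C5–C6=O oxadiene; closure on oxygen gives an O,S-acetal that should re-ionise under the Lewis acid, so the irreversible C–C closure is expected to prevail.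

Step 5
Reactants: 10 (2S,4aS)-4a-methyl-6-(phenylsulfanyl)-2-(propan-2-yl)-8-[(trimethylsilyl)methyl]-3,4,4a,5,6,7-hexahydronaphthalen-1(2H)-one
Product: 11 (2S,4aS,8aS)-4a-methyl-8-methylidene-6-(phenylsulfanyl)-2-(propan-2-yl)octahydronaphthalen-1(2H)-one, epimers at the sulfur-bearing carbon
Conditions: Bu4NF (1.1 equiv), AcOH (3 equiv), THF, −40 → 0 °C
Reagents that add atoms: none
Why: Fluoride should cleave the vinylogous α-silyl ketone to the exocyclic dienolate, whose kinetic α-protonation at C5 (deconjugative protonation) gives the β,γ-unsaturated ketone with the C4(15) methylidene, the proton entering anti to the axial C10 methyl to give the trans ring fusion, which is also the more stable one.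

Step 6
Reactants: 11 (2S,4aS,8aS)-4a-methyl-8-methylidene-6-(phenylsulfanyl)-2-(propan-2-yl)octahydronaphthalen-1(2H)-one
Product: 12 (1S,2S,4aR,8aS)-4a-methyl-8-methylidene-2-(propan-2-yl)decahydronaphthalen-1-ol
Conditions: Li, NH3 (l), THF, t-BuOH, −78 °C; then NH4Cl
Reagents that add atoms: none
Why: Dissolving-metal reduction should cleave the alkyl–sulfur bond of the aryl sulfide and reduce the ketone through its ketyl to the thermodynamically preferred equatorial 6α-alcohol (all ring B substituents equatorial), while the isolated methylidene group is inert.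

Step 7
Reactants: 12 (1S,2S,4aR,8aS)-4a-methyl-8-methylidene-2-(propan-2-yl)decahydronaphthalen-1-ol; 13 (2E)-3-[4-(acetyloxy)phenyl]prop-2-enoic acid
Product: 14 (1S,2S,4aR,8aS)-4a-methyl-8-methylidene-2-(propan-2-yl)decahydronaphthalen-1-yl (2E)-3-[4-(acetyloxy)phenyl]prop-2-enoate
Conditions: DCC, DMAP (0.2 equiv), CH2Cl2, 0 °C → rt
Reagents that add atoms: none
Why: Steglich esterification should acylate the hindered equatorial alcohol with retention at C6, the phenol being masked as its acetate to prevent self-acylation.

Step 8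
Reactants: 14 (1S,2S,4aR,8aS)-4a-methyl-8-methylidene-2-(propan-2-yl)decahydronaphthalen-1-yl (2E)-3-[4-(acetyloxy)phenyl]prop-2-enoate
Product: 15 (1S,2S,4aR,8aS)-4a-methyl-8-methylidene-2-(propan-2-yl)decahydronaphthalen-1-yl (2E)-3-(4-hydroxyphenyl)prop-2-enoate
Conditions: pyrrolidine (3 equiv), CH2Cl2, 0 °C → rt
Reagents that add atoms: none
Why: Aminolysis should remove the activated aryl acetate far faster than the hindered conjugated ester, freeing the phenol without touching the (E)-alkene or any stereocentre.

Compound list
1 | (−)-menthone, (2S,5R)-5-methyl-2-(propan-2-yl)cyclohexan-1-one | CC(C)[C@@H]1CC[C@@H](C)CC1=O | starting material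
2 | trimethyl{[(3R,6S)-3-methyl-6-(propan-2-yl)cyclohex-1-en-1-yl]oxy}silane (kinetic silyl enol ether, formed in the flask) | CC(C)[C@@H]1CC[C@@H](C)C=C1O[Si](C)(C)C | intermediate
3 | (S)-piperitone, (6S)-3-methyl-6-(propan-2-yl)cyclohex-2-en-1-one | CC(C)[C@@H]1CCC(C)=CC1=O | intermediate
4 | (6S)-2-iodo-3-methyl-6-(propan-2-yl)cyclohex-2-en-1-one | CC(C)[C@@H]1CCC(C)=C(I)C1=O | intermediate
5 | 2-bromo-3-(trimethylsilyl)prop-1-ene | C=C(Br)C[Si](C)(C)C | starting material
6 | [3-(trimethylsilyl)prop-1-en-2-yl]magnesium bromide (formed in the flask) | C=C([Mg]Br)C[Si](C)(C)C | intermediate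
7 | [3-(trimethylsilyl)prop-1-en-2-yl]zinc bromide (formed in the flask) | C=C([Zn]Br)C[Si](C)(C)C | intermediate
8 | (6S)-3-methyl-6-(propan-2-yl)-2-[3-(trimethylsilyl)prop-1-en-2-yl]cyclohex-2-en-1-one | CC(C)[C@@H]1CCC(C)=C(C(=C)C[Si](C)(C)C)C1=O | intermediate
9 | phenyl vinyl sulfide, (ethenylsulfanyl)benzene | C=CSc1ccccc1 | starting material
10 | (2S,4aS)-4a-methyl-6-(phenylsulfanyl)-2-(propan-2-yl)-8-[(trimethylsilyl)methyl]-3,4,4a,5,6,7-hexahydronaphthalen-1(2H)-one, epimers at the sulfur-bearing carbon (eudesmane numbering: 2-phenylsulfanyl-15-trimethylsilyl-eudesm-4-en-6-one, 7β-isopropyl, 10β-methyl) | O=C1[C@H](C(C)C)CC[C@@]2(C)CC(Sc3ccccc3)CC(C[Si](C)(C)C)=C12 | intermediate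
11 | (2S,4aS,8aS)-4a-methyl-8-methylidene-6-(phenylsulfanyl)-2-(propan-2-yl)octahydronaphthalen-1(2H)-one, epimers at the sulfur-bearing carbon (2-phenylsulfanyl-5α-eudesm-4(15)-en-6-one) | O=C1[C@H](C(C)C)CC[C@@]2(C)CC(Sc3ccccc3)CC(=C)[C@H]12 | intermediate
12 | (1S,2S,4aR,8aS)-4a-methyl-8-methylidene-2-(propan-2-yl)decahydronaphthalen-1-ol (5α-eudesm-4(15)-en-6α-ol) | C=C1CCC[C@]2(C)CC[C@@H](C(C)C)[C@H](O)[C@@H]12 | intermediate
13 | (2E)-3-[4-(acetyloxy)phenyl]prop-2-enoic acid | CC(=O)Oc1ccc(/C=C/C(=O)O)cc1 | starting material
14 | (1S,2S,4aR,8aS)-4a-methyl-8-methylidene-2-(propan-2-yl)decahydronaphthalen-1-yl (2E)-3-[4-(acetyloxy)phenyl]prop-2-enoate | C=C1CCC[C@]2(C)CC[C@@H](C(C)C)[C@H](OC(=O)/C=C/c3ccc(OC(C)=O)cc3)[C@@H]12 | intermediate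
15 | (1S,2S,4aR,8aS)-4a-methyl-8-methylidene-2-(propan-2-yl)decahydronaphthalen-1-yl (2E)-3-(4-hydroxyphenyl)prop-2-enoate (CNP0321375.1) | C=C1CCC[C@]2(C)CC[C@@H](C(C)C)[C@H](OC(=O)/C=C/c3ccc(O)cc3)[C@@H]12 | target

Total step count: 8. Longest linear sequence: 8 steps (1 → 15).

Steps most likely to fail

The cycloaddition of step 4 carries the most risk. The thionium intermediate may close on the enone oxygen instead of on C3 (hetero-Diels–Alder periselectivity), addition at the fully substituted C10 may be too slow, or the two faces of C10 may be poorly discriminated. The fallback sets out from 8 and removes the carbonyl from the diene. 1,2-Reduction with LiBH(s-Bu)3 (hydride anti to the isopropyl group) should give the cis allylic alcohol F1, and silylation (t-BuMe2SiOTf, 2,6-lutidine) its silyl ether F2. The now electron-rich diene of F2 should undergo a normal-demand thermal Diels–Alder reaction with phenyl vinyl sulfone (toluene, 110 °C, or 12 kbar) on the face anti to the pseudoaxial silyloxy group, forming the same two bonds in the sulfone adduct F3. Bu4NF should then free the allylic alcohol F4, Dess–Martin oxidation should give the enone F5, the conditions of step 5 the β,γ-unsaturated ketone F6, and the conditions of step 6 (a sulfone cleaved in place of a sulfide) return the route to 12.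

In step 5 the dienolate may be protonated at C15 or re-conjugate under base, which would leave a conjugated enone with a C15 methyl group, or C5 may be protonated from the β face. The fallback sets out from 10: desilylative O-acetylation (CsF, Ac2O, MeCN) should give the cross-conjugated dienyl acetate F7. NaBH4 in EtOH should then release the β,γ-unsaturated ketone from the enol ester and reduce it at once, before it can conjugate, to the homoallylic 6β-alcohol F8. Dess–Martin oxidation buffered with NaHCO3 rejoins the route at 11.

In step 6 amide base may isomerise the β,γ-unsaturated ketone before electron transfer, the C2 radical may be captured across the ring by the ketyl, or C–S cleavage may stay incomplete. The fallback sets out from 11 and separates the two reductions. SmI2, H2O and Et3N in THF should reduce the ketone alone, under thermodynamic control, to the 6α-alcohol F9. After deprotonation of the alcohol with BuLi, reductive lithiation of the sulfide with lithium 4,4′-di-tert-butylbiphenylide and a methanol quench rejoins the route at 12.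

Further compounds
F1 | step 4 | (1R,6S)-3-methyl-6-(propan-2-yl)-2-[3-(trimethylsilyl)prop-1-en-2-yl]cyclohex-2-en-1-ol (hydroxyl cis to isopropyl) | O[C@@H]1[C@H](C(C)C)CCC(C)=C1C(=C)C[Si](C)(C)C
F2 | step 4 | tert-butyldimethylsilyl ether of F1 | CC(C)(C)[Si](C)(C)O[C@@H]1[C@H](C(C)C)CCC(C)=C1C(=C)C[Si](C)(C)C
F3 | step 4 | 6β-(tert-butyldimethylsilyloxy)-1-(phenylsulfonyl)-15-(trimethylsilyl)eudesm-4-ene (7β-isopropyl, 10β-methyl, epimers at C1) | CC(C)(C)[Si](C)(C)O[C@@H]1[C@H](C(C)C)CC[C@@]2(C)C(S(=O)(=O)c3ccccc3)CCC(C[Si](C)(C)C)=C12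
F4 | step 4 | 1-(phenylsulfonyl)-15-(trimethylsilyl)eudesm-4-en-6β-ol (epimers at C1) | O[C@@H]1[C@H](C(C)C)CC[C@@]2(C)C(S(=O)(=O)c3ccccc3)CCC(C[Si](C)(C)C)=C12
F5 | step 4 | 1-(phenylsulfonyl)-15-(trimethylsilyl)eudesm-4-en-6-one (epimers at C1) | O=C1[C@H](C(C)C)CC[C@@]2(C)C(S(=O)(=O)c3ccccc3)CCC(C[Si](C)(C)C)=C12
F6 | step 4 | 1-(phenylsulfonyl)-5α-eudesm-4(15)-en-6-one (epimers at C1) | O=C1[C@H](C(C)C)CC[C@@]2(C)C(S(=O)(=O)c3ccccc3)CCC(=C)[C@H]12
F7 | step 5 | 2-(phenylsulfanyl)eudesma-4(15),5-dien-6-yl acetate (epimers at C2) | CC(=O)OC1=C2C(=C)CC(Sc3ccccc3)C[C@]2(C)CC[C@H]1C(C)C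
F8 | step 5 | 2-(phenylsulfanyl)-5α-eudesm-4(15)-en-6β-ol (epimers at C2) | O[C@@H]1[C@H](C(C)C)CC[C@@]2(C)CC(Sc3ccccc3)CC(=C)[C@H]12
F9 | step 6 | 2-(phenylsulfanyl)-5α-eudesm-4(15)-en-6α-ol (epimers at C2) | C=C1CC(Sc3ccccc3)C[C@]2(C)CC[C@@H](C(C)C)[C@H](O)[C@@H]12
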